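**Plan** (germacrane numbering: carbocycle C1–C10; C11(=C13H2)–C12(=O) on C7; C14 on C10; C15 on C4; target is 1R,3R,6R,7R,8R,10R with a 4Z alkene)

- Cuts, in retrosynthetic order: lactone O–C6; C5=C6 (ring-closing metathesis); both oxiranes (one double Shi epoxidation); C7–C11 (iridium-catalysed branched allylic alkylation, C13 then added by Mannich methylenation); C1–C2 and C10–C14 (carboalumination/allylation); C8–C9 (propargylation).
- Forward order: the open chain C6–C7–C8–C9–C10=C1–C2–C3=C4–C5 is built first, then the C7 branch, then both oxiranes, then the ten-membered carbocycle, and the γ-lactone last.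
- Enabling feature: the cis-1,4-dioxygenated Z-2-ene O–C6–C5=C4(C15)–C3–OH inside the ten-membered ring, with the C12 carboxyl two atoms from C6. It is the retron of a strain-releasing syn-1,4 opening of a C3–C4 oxirane through a C4–C5–C6 π-allyl.
- That one event makes the O–C6 bond, the C6 centre, the 4Z-alkene and the unprotected C3–OH.
- Stereochemistry: C8 from a chiral-phosphoric-acid propargylation; C7 from the iridium catalyst; C1, C10 and C3 (with C4 of the precursor) from the D-fructose-derived dioxirane; C6 by 1,3-transfer from C4 (double inversion at palladium).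

Key step: step 14

Assumption: the absolute sense of the two enantioselective catalysts (steps 2 and 8) follows the facial models given in their Why lines; the mirror-image catalyst would be used if a model gave the opposite face.

**Step 1**
Reactants: 1 (2Z)-3-methylpent-2-en-4-yn-1-ol
Product: 2 (3Z)-5-bromo-3-methylpent-3-en-1-yne
Conditions: PBr3 (0.4 equiv), pyridine (cat.), Et2O, −10 to 0 °C
Reagents that add atoms: phosphorus tribromide, BrP(Br)Br
Why: SN2 displacement of the primary allylic alcohol through its phosphite ester at low temperature should keep the Z-geometry and avoid allylic transposition.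

**Step 2**
Reactants: 3 ethyl (2E)-4-oxobut-2-enoate; 4 allenylboronic acid pinacol ester
Product: 5 ethyl (2E,4R)-4-hydroxyhept-2-en-6-ynoate
Conditions: (R)-3,3′-bis(2,4,6-triisopropylphenyl)-1,1′-binaphthyl-2,2′-diyl hydrogen phosphate (5 mol %), 4 Å MS, toluene, −20 °C; aq. NaHCO3 work-up
Reagents that add atoms: none
Why: Chiral-phosphoric-acid-catalysed propargylation (SE2′ addition of the allenylboronate through a closed six-membered transition state) should add to the Re face of the formyl group, as with aryl and alkenyl aldehydes, and so set C8 as R without touching the enoate.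

**Step 3**
Reactants: 5 ethyl (2E,4R)-4-hydroxyhept-2-en-6-ynoate
Product: 6 (2E,4R)-hept-2-en-6-yne-1,4-diol
Conditions: i-Bu2AlH (3.5 equiv), CH2Cl2, −78 to −40 °C; aq. Rochelle salt
Reagents that add atoms: none
Why: 1,2-Reduction of the α,β-unsaturated ester with DIBAL-H should give the allylic alcohol and leave the alkyne and the stereocentre alone.

**Step 4**
Reactants: 6 (2E,4R)-hept-2-en-6-yne-1,4-diol; 2 (3Z)-5-bromo-3-methylpent-3-en-1-yne
Product: 8 (2E,4R,6E,9Z)-6,10-dimethyldodeca-2,6,9-trien-11-yne-1,4-diol, via alkenylalane 7 (not isolated)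
Conditions: Me3Al (4 equiv), Cp2ZrCl2 (0.3 equiv), CH2Cl2, 0 °C to rt; excess Me3Al removed in vacuo; then 2, Pd(PPh3)4 (5 mol %), THF, rt; aq. Rochelle salt
Reagents that add atoms: trimethylaluminium, C[Al](C)C
Why: Negishi zirconium-catalysed syn-carboalumination of the terminal alkyne (both hydroxyls held as aluminium alkoxides) should place C14 on C10 and aluminium on C1 (E), and palladium-catalysed alkenyl–allyl coupling at the CH2 terminus of the bromide should form C1–C2 with both alkene geometries kept.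

**Step 5**
Reactants: 8 (2E,4R,6E,9Z)-6,10-dimethyldodeca-2,6,9-trien-11-yne-1,4-diol
Product: 9 (2E,4R,6E,9Z)-6,10-dimethyldodeca-2,6,9,11-tetraene-1,4-diol
Conditions: H2 (1 atm), Pd/CaCO3 poisoned with Pb(OAc)2 (Lindlar catalyst), quinoline, EtOAc, rt, stopped after 1 equiv H2
Reagents that add atoms: none
Why: Lindlar semi-hydrogenation should reduce only the terminal alkyne, the sole alkyne in the molecule, to the vinyl end of the Z-diene.

**Step 6**
Reactants: 9 (2E,4R,6E,9Z)-6,10-dimethyldodeca-2,6,9,11-tetraene-1,4-diol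
Product: 10 (2E,4R,6E,9Z)-4-hydroxy-6,10-dimethyldodeca-2,6,9,11-tetraen-1-yl methyl carbonate
Conditions: ClCO2Me (1.05 equiv), pyridine, CH2Cl2, −30 °C
Reagents that add atoms: methyl chloroformate, COC(=O)Cl
Why: Acylation at low temperature should be selective for the unhindered primary allylic hydroxyl over the secondary one.

**Step 7**
Reactants: 10 (2E,4R,6E,9Z)-4-hydroxy-6,10-dimethyldodeca-2,6,9,11-tetraen-1-yl methyl carbonate; 11 3-methylbutanoic anhydride
Product: 12 (2E,4R,6E,9Z)-1-[(methoxycarbonyl)oxy]-6,10-dimethyldodeca-2,6,9,11-tetraen-4-yl 3-methylbutanoate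
Conditions: Et3N (2 equiv), DMAP (10 mol %), CH2Cl2, 0 °C to rt
Reagents that add atoms: none
Why: DMAP-catalysed esterification of the remaining secondary alcohol installs the C8 isovalerate of the target with the C8–O bond untouched.

**Step 8**
Reactants: 12 (2E,4R,6E,9Z)-1-[(methoxycarbonyl)oxy]-6,10-dimethyldodeca-2,6,9,11-tetraen-4-yl 3-methylbutanoate; 13 di-tert-butyl propanedioate
Product: 14 di-tert-butyl 2-[(3R,4R,6E,9Z)-6,10-dimethyl-4-[(3-methylbutanoyl)oxy]dodeca-1,6,9,11-tetraen-3-yl]propanedioate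
Conditions: [Ir(cod)Cl]2 (2 mol %), (Sa)-1,1′-binaphthyl-2,2′-diyl N,N-bis[(S)-1-phenylethyl]phosphoramidite (4 mol %), 1,5,7-triazabicyclo[4.4.0]dec-5-ene (8 mol %), THF, rt to 40 °C, no added salt
Reagents that add atoms: none
Why: Iridium-catalysed asymmetric allylic alkylation, in which the cyclometallated iridium–phosphoramidite ionises the primary carbonate (CO2 and methoxide leave, methoxide deprotonates the malonate) and the malonate attacks the substituted allyl terminus C7 anti to iridium, should give the branched vinyl product with C7 set as R by the ligand, which is also the Felkin-type sense (attack anti to the C8–O bond).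

**Step 9**
Reactants: 14 di-tert-butyl 2-[(3R,4R,6E,9Z)-6,10-dimethyl-4-[(3-methylbutanoyl)oxy]dodeca-1,6,9,11-tetraen-3-yl]propanedioate
Product: 15 2-[(3R,4R,6E,9Z)-6,10-dimethyl-4-[(3-methylbutanoyl)oxy]dodeca-1,6,9,11-tetraen-3-yl]propanedioic acid
Conditions: Me3SiOTf (3 equiv), 2,6-lutidine (4 equiv), CH2Cl2, 0 °C; then pH 4 citrate buffer
Reagents that add atoms: none
Why: Silyl-triflate-mediated cleavage of the two tert-butyl esters (loss of isobutene, silyl esters hydrolysed on work-up) is non-protic and should spare the isovalerate, the diene and the trisubstituted alkene.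

**Step 10**
Reactants: 15 2-[(3R,4R,6E,9Z)-6,10-dimethyl-4-[(3-methylbutanoyl)oxy]dodeca-1,6,9,11-tetraen-3-yl]propanedioic acid
Product: 16 (3R,4R,6E,9Z)-3-ethenyl-6,10-dimethyl-2-methylidene-4-[(3-methylbutanoyl)oxy]dodeca-6,9,11-trienoic acid
Conditions: (CH2O)n (4 equiv), Et2NH (1.5 equiv), EtOAc, 70 °C
Reagents that add atoms: formaldehyde (as paraformaldehyde), C=O
Why: Mannich reaction of the malonic acid followed by decarboxylative elimination of the amine should give the 2-substituted acrylic acid (C13 from formaldehyde), and C7 is not acidic under these conditions.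

**Step 11**
Reactants: 16 (3R,4R,6E,9Z)-3-ethenyl-6,10-dimethyl-2-methylidene-4-[(3-methylbutanoyl)oxy]dodeca-6,9,11-trienoic acid
Product: 17 2-(trimethylsilyl)ethyl (3R,4R,6E,9Z)-3-ethenyl-6,10-dimethyl-2-methylidene-4-[(3-methylbutanoyl)oxy]dodeca-6,9,11-trienoate
Conditions: Me3SiCH2CH2OH (1.5 equiv), N-(3-dimethylaminopropyl)-N′-ethylcarbodiimide hydrochloride (1.3 equiv), DMAP (10 mol %), CH2Cl2, 0 °C to rt
Reagents that add atoms: 2-(trimethylsilyl)ethanol, C[Si](C)(C)CCO
Why: Carbodiimide esterification masks the acid as a fluoride-labile ester, so that no free carboxylic acid sits beside the acid-sensitive vinyl oxirane in steps 12 and 13.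

**Step 12**
Reactants: 17 2-(trimethylsilyl)ethyl (3R,4R,6E,9Z)-3-ethenyl-6,10-dimethyl-2-methylidene-4-[(3-methylbutanoyl)oxy]dodeca-6,9,11-trienoate
Product: 18 2-(trimethylsilyl)ethyl (3R,4R)-3-ethenyl-5-[(2R,3R)-3-{[(2R,3S)-3-ethenyl-3-methyloxiran-2-yl]methyl}-2-methyloxiran-2-yl]-2-methylidene-4-[(3-methylbutanoyl)oxy]pentanoate
Conditions: 1,2:4,5-di-O-isopropylidene-β-D-erythro-2,3-hexodiulo-2,6-pyranose (D-fructose-derived ketone, 0.6 equiv), Oxone (2KHSO5·KHSO4·K2SO4), K2CO3, Bu4NHSO4 (cat.), MeCN/CH2(OMe)2/aq. Na2B4O7–Na2EDTA buffer (pH 10.5), 0 °C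
Reagents that add atoms: potassium peroxymonosulfate (from Oxone), [K+].[O-]S(=O)(=O)OO
Why: Shi epoxidation, in which the chiral dioxirane attacks only the two electron-rich trisubstituted alkenes (the diene at its trisubstituted end, not the vinyl groups or the acrylate) through a spiro transition state with the single vinylic H of each alkene in the hindered quadrant, should give R at both CH carbons, i.e. the (1R,10R)-trans- and (3R,4S)-cis-oxiranes.

**Step 13**
Reactants: 18 2-(trimethylsilyl)ethyl (3R,4R)-3-ethenyl-5-[(2R,3R)-3-{[(2R,3S)-3-ethenyl-3-methyloxiran-2-yl]methyl}-2-methyloxiran-2-yl]-2-methylidene-4-[(3-methylbutanoyl)oxy]pentanoate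
Product: 19 2-(trimethylsilyl)ethyl (1R,3R,4S,5Z,7R,8R,10R)-1,10:3,4-diepoxy-8-[(3-methylbutanoyl)oxy]germacra-5,11(13)-dien-12-oate
Conditions: second-generation Grubbs catalyst (H2IMes)(PCy3)Cl2Ru=CHPh (10 mol %), CH2Cl2 (1 mM), 40 °C
Reagents that add atoms: none
Why: Ring-closing metathesis of the two monosubstituted vinyl groups should give the ten-membered carbocycle as the less strained Z-alkene, and it is run only after the 1(10)-alkene is epoxidised because that alkene and the C7 vinyl form a 1,6-diene that would otherwise close to a cyclopentene.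

**Step 14**
Reactants: 19 2-(trimethylsilyl)ethyl (1R,3R,4S,5Z,7R,8R,10R)-1,10:3,4-diepoxy-8-[(3-methylbutanoyl)oxy]germacra-5,11(13)-dien-12-oate
Product: 21 (1R,3R,4Z,6R,7R,8R,10R)-1,10-epoxy-3-hydroxy-8-[(3-methylbutanoyl)oxy]germacra-4,11(13)-dien-12,6-olide (CNP0300193.1), via carboxylate 20 (not isolated)
Conditions: Bu4NF (1.3 equiv), THF, 0 °C; then (CF3)2CHOH (1.5 equiv), Pd2(dba)3·CHCl3 (2.5 mol %), P(OiPr)3 (20 mol %), THF (5 mM), 0 °C to rt
Reagents that add atoms: none
Why: Fluoride cleaves the silylethyl ester to carboxylate 20, zerovalent palladium then ionises the only allylic C–O bond (C4–O of the vinyl oxirane) anti to oxygen and with release of ring strain to a C4–C5–C6 π-allyl carrying the C3 alkoxide, and the C12 carboxylate attacks C6 on the face away from palladium. The closest known reaction type is the palladium-catalysed cis-1,4-addition of carboxylic acids to cyclic 1,3-diene monoepoxides, together with π-allyl lactonisation of alkenoic acids. One ring closes, the γ-lactone O–C12–C11–C7–C6, in a 5-exo mode with respect to the allyl unit. C6 (R) is controlled by C4 through double inversion (the lactone oxygen enters on the face the oxirane oxygen left), C3 keeps its C–O bond and configuration, and the new C4=C5 alkene is Z because the carbocycle holds C3 and C7 both anti on the allyl, whereas the alternative with C15 anti would clash with C7. The step needs attack at C6 rather than C4, which the five- versus seven-membered ring size secures, and needs the 1,10-oxirane and the isovalerate left alone, which holds because neither is allylic; the phosphite ligand avoids conjugate addition to the methylene lactone and hexafluoropropan-2-ol protonates the C3 alkoxide.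

**Compound list**

1 | (2Z)-3-methylpent-2-en-4-yn-1-ol | OC/C=C(/C)C#C | starting material
2 | (3Z)-5-bromo-3-methylpent-3-en-1-yne | BrC/C=C(/C)C#C | intermediate
3 | ethyl (2E)-4-oxobut-2-enoate | CCOC(=O)/C=C/C=O | starting material
4 | allenylboronic acid pinacol ester (4,4,5,5-tetramethyl-2-(propa-1,2-dien-1-yl)-1,3,2-dioxaborolane) | C=C=CB1OC(C)(C)C(C)(C)O1 | starting material
5 | ethyl (2E,4R)-4-hydroxyhept-2-en-6-ynoate | CCOC(=O)/C=C/[C@H](O)CC#C | intermediate
6 | (2E,4R)-hept-2-en-6-yne-1,4-diol | OC/C=C/[C@H](O)CC#C | intermediate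
7 | (2E,4R,6E)-7-(dimethylalumanyl)-6-methylhepta-2,6-diene-1,4-diol as its bis(dimethylaluminium) alkoxide | C[Al](C)OC/C=C/[C@H](O[Al](C)C)C/C(C)=C/[Al](C)C | intermediate (not isolated)
8 | (2E,4R,6E,9Z)-6,10-dimethyldodeca-2,6,9-trien-11-yne-1,4-diol | OC/C=C/[C@H](O)C/C(C)=C/C/C=C(/C)C#C | intermediate
9 | (2E,4R,6E,9Z)-6,10-dimethyldodeca-2,6,9,11-tetraene-1,4-diol | OC/C=C/[C@H](O)C/C(C)=C/C/C=C(/C)C=C | intermediate
10 | (2E,4R,6E,9Z)-4-hydroxy-6,10-dimethyldodeca-2,6,9,11-tetraen-1-yl methyl carbonate | COC(=O)OC/C=C/[C@H](O)C/C(C)=C/C/C=C(/C)C=C | intermediate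
11 | 3-methylbutanoic anhydride | CC(C)CC(=O)OC(=O)CC(C)C | starting material
12 | (2E,4R,6E,9Z)-1-[(methoxycarbonyl)oxy]-6,10-dimethyldodeca-2,6,9,11-tetraen-4-yl 3-methylbutanoate | COC(=O)OC/C=C/[C@H](OC(=O)CC(C)C)C/C(C)=C/C/C=C(/C)C=C | intermediate
13 | di-tert-butyl propanedioate | CC(C)(C)OC(=O)CC(=O)OC(C)(C)C | starting material
14 | di-tert-butyl 2-[(3R,4R,6E,9Z)-6,10-dimethyl-4-[(3-methylbutanoyl)oxy]dodeca-1,6,9,11-tetraen-3-yl]propanedioate | C=C[C@@H]([C@H](OC(=O)CC(C)C)C/C(C)=C/C/C=C(/C)C=C)C(C(=O)OC(C)(C)C)C(=O)OC(C)(C)C | intermediate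
15 | 2-[(3R,4R,6E,9Z)-6,10-dimethyl-4-[(3-methylbutanoyl)oxy]dodeca-1,6,9,11-tetraen-3-yl]propanedioic acid | C=C[C@@H]([C@H](OC(=O)CC(C)C)C/C(C)=C/C/C=C(/C)C=C)C(C(=O)O)C(=O)O | intermediate
16 | (3R,4R,6E,9Z)-3-ethenyl-6,10-dimethyl-2-methylidene-4-[(3-methylbutanoyl)oxy]dodeca-6,9,11-trienoic acid | C=C[C@@H]([C@H](OC(=O)CC(C)C)C/C(C)=C/C/C=C(/C)C=C)C(=C)C(=O)O | intermediate
17 | 2-(trimethylsilyl)ethyl (3R,4R,6E,9Z)-3-ethenyl-6,10-dimethyl-2-methylidene-4-[(3-methylbutanoyl)oxy]dodeca-6,9,11-trienoate | C=C[C@@H]([C@H](OC(=O)CC(C)C)C/C(C)=C/C/C=C(/C)C=C)C(=C)C(=O)OCC[Si](C)(C)C | intermediate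
18 | 2-(trimethylsilyl)ethyl (3R,4R)-3-ethenyl-5-[(2R,3R)-3-{[(2R,3S)-3-ethenyl-3-methyloxiran-2-yl]methyl}-2-methyloxiran-2-yl]-2-methylidene-4-[(3-methylbutanoyl)oxy]pentanoate | C=C[C@@H]([C@H](OC(=O)CC(C)C)C[C@@]1(C)O[C@@H]1C[C@H]1O[C@@]1(C)C=C)C(=C)C(=O)OCC[Si](C)(C)C | intermediate
19 | 2-(trimethylsilyl)ethyl (1R,3R,4S,5Z,7R,8R,10R)-1,10:3,4-diepoxy-8-[(3-methylbutanoyl)oxy]germacra-5,11(13)-dien-12-oate | C=C(C(=O)OCC[Si](C)(C)C)[C@H]1/C=C\[C@]2(C)O[C@@H]2C[C@H]2O[C@]2(C)C[C@H]1OC(=O)CC(C)C | intermediate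
20 | tetrabutylammonium (1R,3R,4S,5Z,7R,8R,10R)-1,10:3,4-diepoxy-8-[(3-methylbutanoyl)oxy]germacra-5,11(13)-dien-12-oate | C=C(C(=O)[O-])[C@H]1/C=C\[C@]2(C)O[C@@H]2C[C@H]2O[C@]2(C)C[C@H]1OC(=O)CC(C)C.CCCC[N+](CCCC)(CCCC)CCCC | intermediate (not isolated)
21 | (1R,3R,4Z,6R,7R,8R,10R)-1,10-epoxy-3-hydroxy-8-[(3-methylbutanoyl)oxy]germacra-4,11(13)-dien-12,6-olide | C=C1C(=O)O[C@@H]2/C=C(/C)[C@H](O)C[C@H]3O[C@]3(C)C[C@@H](OC(=O)CC(C)C)[C@@H]12 | target

**Step count and risks**

Total: 14 steps. Longest linear sequence: 13 steps (3 to 21, steps 2–14); step 1 is a one-step branch.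

Step 13 (ring closure). What may go wrong: oligomerisation, slow engagement of the hindered oxirane-bearing vinyl group, or chelation of the ruthenium alkylidene by the neighbouring acrylate ester. The fallback closes the ring at the malonate stage and builds the acrylate afterwards. It sets out from 15. Both acid groups are esterified (Me3SiCH2CH2OH, carbodiimide, DMAP) to the bis[2-(trimethylsilyl)ethyl] malonate F1. Shi epoxidation under the conditions of step 12 should give the bis-oxirane malonate F2. Ring-closing metathesis with the second-generation Grubbs catalyst, now without any acrylate alkene and with a bulkier C7 substituent favouring the folded rotamer, should give the macrocyclic malonate F3. Bu4NF should release the macrocyclic malonic acid F4. Mannich methylenation (aq. CH2O, Et2NH, THF, rt to 40 °C) should give the macrocyclic acrylic acid F5. F5 is treated at once with Pd2(dba)3·CHCl3 and P(OiPr)3 without fluoride, the free acid serving as its own proton source, and the route is rejoined at 21.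

Step 14 (key lactonisation). What may go wrong: scrambling of the π-allyl geometry, β-hydride elimination to a dienol before ring closure, or re-ionisation of the allylic lactone. The fallback makes the same O–C6 bond by known non-palladium chemistry. It sets out from carboxylate 20. Iodolactonisation (I2, NaHCO3, MeCN/H2O, 0 °C) should form the iodonium ion on the C5=C6 face anti to the allylic oxirane oxygen, and the carboxylate should close onto C6 anti to iodine, giving the 5-iodo γ-lactone F6 with the C3–C4 oxirane intact. Zinc dust with NH4Cl in EtOH at rt should then open the iodo-oxirane reductively (C5–I and C4–O anti-periplanar) to the C4=C5 alkene and the C3 hydroxyl, which is 21.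

Step 8 (allylic alkylation). What may go wrong: attack at the unsubstituted allyl terminus (linear product) or poor diastereocontrol beside the C8 ester. The fallback replaces allylic substitution by a [3,3]-sigmatropic rearrangement. It sets out from 9. The primary hydroxyl is esterified with tert-butyl hydrogen malonate (diisopropylcarbodiimide, DMAP cat., CH2Cl2, −20 °C) to the allyl tert-butyl malonate F7. Anhydride 11 with DMAP gives the C8 isovalerate F8. Ireland–Claisen rearrangement (LiHMDS 1.1 equiv, Me3SiCl, THF, −78 to 50 °C; only the malonate is enolised) through a chair transition state should form C7–C11 anti to the C8–O bond with H-8 eclipsing the alkene, which is the 7R isomer, and give the malonic half-ester F9. Me3SiOTf with 2,6-lutidine then gives 15, where the route is rejoined.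

**Further compounds**

F1 | step 13 | bis[2-(trimethylsilyl)ethyl] 2-[(3R,4R,6E,9Z)-6,10-dimethyl-4-[(3-methylbutanoyl)oxy]dodeca-1,6,9,11-tetraen-3-yl]propanedioate | C=C[C@@H]([C@H](OC(=O)CC(C)C)C/C(C)=C/C/C=C(/C)C=C)C(C(=O)OCC[Si](C)(C)C)C(=O)OCC[Si](C)(C)C
F2 | step 13 | bis[2-(trimethylsilyl)ethyl] malonate of the (1R,10R):(3R,4S)-bis-oxirane (open chain; germacrane locants) | C=C[C@@H]([C@H](OC(=O)CC(C)C)C[C@@]1(C)O[C@@H]1C[C@H]1O[C@@]1(C)C=C)C(C(=O)OCC[Si](C)(C)C)C(=O)OCC[Si](C)(C)C
F3 | step 13 | bis[2-(trimethylsilyl)ethyl] 2-[(1R,3R,4S,5Z,7R,8R,10R)-1,10:3,4-diepoxy-8-[(3-methylbutanoyl)oxy]cyclodec-5-en-7-yl]propanedioate (germacrane locants) | C[Si](C)(C)CCOC(=O)C(C(=O)OCC[Si](C)(C)C)[C@H]1/C=C\[C@]2(C)O[C@@H]2C[C@H]2O[C@]2(C)C[C@H]1OC(=O)CC(C)C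
F4 | step 13 | macrocyclic malonic acid corresponding to F3 | OC(=O)C(C(=O)O)[C@H]1/C=C\[C@]2(C)O[C@@H]2C[C@H]2O[C@]2(C)C[C@H]1OC(=O)CC(C)C
F5 | step 13 | (1R,3R,4S,5Z,7R,8R,10R)-1,10:3,4-diepoxy-8-[(3-methylbutanoyl)oxy]germacra-5,11(13)-dien-12-oic acid | C=C(C(=O)O)[C@H]1/C=C\[C@]2(C)O[C@@H]2C[C@H]2O[C@]2(C)C[C@H]1OC(=O)CC(C)C
F6 | step 14 | 5-iodo-1,10:3,4-diepoxy-8-[(3-methylbutanoyl)oxy]germacr-11(13)-en-12,6-olide (iodine on C5 anti to the lactone oxygen on C6) | C=C1C(=O)O[C@@H]2[C@@H](I)[C@]3(C)O[C@@H]3C[C@H]3O[C@]3(C)C[C@@H](OC(=O)CC(C)C)[C@@H]12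
F7 | step 8 | tert-butyl (2E,4R,6E,9Z)-4-hydroxy-6,10-dimethyldodeca-2,6,9,11-tetraen-1-yl propanedioate | CC(C)(C)OC(=O)CC(=O)OC/C=C/[C@H](O)C/C(C)=C/C/C=C(/C)C=C
F8 | step 8 | tert-butyl (2E,4R,6E,9Z)-6,10-dimethyl-4-[(3-methylbutanoyl)oxy]dodeca-2,6,9,11-tetraen-1-yl propanedioate | CC(C)(C)OC(=O)CC(=O)OC/C=C/[C@H](OC(=O)CC(C)C)C/C(C)=C/C/C=C(/C)C=C
F9 | step 8 | 2-(tert-butoxycarbonyl)-2-[(3R,4R,6E,9Z)-6,10-dimethyl-4-[(3-methylbutanoyl)oxy]dodeca-1,6,9,11-tetraen-3-yl]acetic acid (malonate carbon as a mixture) | C=C[C@@H]([C@H](OC(=O)CC(C)C)C/C(C)=C/C/C=C(/C)C=C)C(C(=O)O)C(=O)OC(C)(C)C
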